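(The earlier runs and the new flask come from a simulation for an exercise; the scatter is artificial.)

The dawn flask stands far lower than the spring flask: at 6.00 min it holds 17.5% complex with one exchanged against 61.9% in spring.

in all of them: starting complex 0.069 M

| run | incoming ligand | scavenger | remark | time |
|---|---|---|---|---|
| dawn | 0.35 equiv | 1.2 equiv | run made earlier |  |
| spring | 2 equiv | 1.2 equiv | run made earlier |  |
| south-west | 0.500 equiv | 1.20 equiv |  | 8.0 min |
| east | 2.50 equiv | 1.20 equiv |  | 8.0 min |

| run | time / min | complex with two exchanged / % | complex with one exchanged / % | starting complex / % |
|---|---|---|---|---|
| dawn | 0.417 | 0.1 | 3.8 | 95.9 |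
| dawn | 1.00 | 0.2 | 6.6 | 93.4 |
| dawn | 2.50 | 0 | 12.7 | 88.8 |
| dawn | 6.00 | 0 | 17.5 | 82.4 |
| spring | 0.667 | 1.6 | 24.3 | 75.0 |
| spring | 2.00 | 3.5 | 46.7 | 50.2 |
| spring | 4.00 | 8.2 | 58.0 | 34.0 |
| spring | 6.00 | 9.9 | 61.9 | 27.5 |

(each reading ± 0.5 percentage points)

- for leaving ligand the idle adduct is counted in
- the earlier runs were read with a standard deviation of 0.5 percentage points
- candidate steps: starting complex + incoming ligand -> leaving ligand + complex with one exchanged; complex with one exchanged + incoming ligand -> leaving ligand + complex with two exchanged; leaving ligand + incoming ligand <-> idle adduct; scavenger + leaving ligand -> scavenged by-product

- which of these holds the largest part of the starting complex at the end of south-west (complex with two exchanged / complex with one exchanged / starting complex)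
- which of these holds the largest part of the starting complex at the end of east (complex with two exchanged / complex with one exchanged / starting complex)
- amount of complex with two exchanged at the end of east, in percent of the starting complex charged

In these two runs I read a double cost: each exchange uses one incoming ligand, and its leaving ligand ties up another as idle adduct. So I take half the charge as a flask's exchange budget, a yardstick for these short times and not a ceiling, with incoming ligand the limiting reagent in dawn. Exchanges made are the complex with one exchanged plus twice the complex with two exchanged. Over the budget, they give the spent share: 100% in dawn and 81.7% in spring.

With its budget spent on first exchanges, south-west keeps about 75.0% starting complex. For east I take spring's share, giving 1.02 exchanges per starting complex. The balance makes the complex with two exchanged half of what those exchanges exceed the complex with one exchanged by. Spring's 61.9% gives 20.1% and leaves 18.0% starting complex. Putting that back along spring's last slope raises the complex with one exchanged to 67.6%, which gives 17.3%. I expect a value between these two, with the complex with one exchanged on top.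

The forecast says starting complex for south-west, complex with one exchanged for east and 18.5%, since “each leaving ligand is captured as idle adduct and takes a second incoming ligand out of play”.

The flasks give starting complex at 73.5% in south-west, and complex with one exchanged at 67.3% with 19.0% complex with two exchanged in east.

    starting complex + incoming ligand → leaving ligand + complex with one exchanged (k = 3.70 M⁻¹ min⁻¹)
    complex with one exchanged + incoming ligand → leaving ligand + complex with two exchanged (k = 0.720 M⁻¹ min⁻¹)
    leaving ligand + incoming ligand ⇌ idle adduct, settled at all times (K = 2800 M⁻¹)
    scavenger + leaving ligand → scavenged by-product (k = 15.0 M⁻¹ min⁻¹)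

East spent 84.3% of its budget, against the 81.7% I assumed. For east left until 15 min, I take dawn's share of 100% and hold the complex with one exchanged at 67.3%, which gives 28.8% complex with two exchanged. That flask holds 65.5% complex with one exchanged and 27.2% complex with two exchanged.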